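**Retrosynthetic overview**

1. The only ring, the 1,2-dioxane O1–O2–C3–C4–C5–C6, is closed in the last step: the O2–C3 bond is made by an enantioselective 6-exo-trig conjugate addition of an acyclic C6 gem-methoxy hydroperoxide to the C2=C3 enoate, followed in the same flask by acid/MeOH equilibration of the C6 ketal.
2. Enabling feature: C3 lies β to the ester carbonyl C1, and C6, linked to it through C4–C5, is a peroxyketal carbon bearing O1 and OMe. C6 is therefore a masked ketone whose configuration can be corrected thermodynamically (axial OMe by the anomeric effect, both carbon substituents equatorial, which is 3S,6R once C3 is S).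
3. The hydroperoxy ketal comes from an achiral keto enoate (H2O2, MeOH); the C6 ketone is made by Negishi acylation of a C7–C22 alkylzinc with a C1–C6 acid chloride.
4. C7–C22: Sonogashira coupling of 5-chloropent-1-yne with (1E)-1-iodoundeca-1,10-diene (Takai olefination of dec-9-enal). C1–C6: cross-metathesis of pent-4-enoic acid with methyl acrylate.
5. Ring order: no ring exists before step 9; the dioxane is the first and last ring formed.

Key step: step 9

Remark on the chemistry: the catalyst of step 9 is the preformed urea–iminophosphorane 1-[3,5-bis(trifluoromethyl)phenyl]-3-[(2S)-3,3-dimethyl-1-{[tris(4-methoxyphenyl)-λ5-phosphanylidene]amino}butan-2-yl]urea ("BIMP urea catalyst"). Its sense of induction cannot be predicted with certainty; it is assumed that a first experiment assigns it and that the (2R)-antipode is used if the (2S)-catalyst gives the 3R series.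

**Route**

Step 1
Reactants: 1 dec-9-en-1-ol
Product: 2 dec-9-enal
Conditions: TEMPO (2,2,6,6-tetramethylpiperidin-1-oxyl, 10 mol %), PhI(OAc)2 (1.1 equiv), CH2Cl2, rt
Reagents that add atoms: none
Why: The oxoammonium (TEMPO/PhI(OAc)2) oxidation of a primary alcohol stops at the aldehyde and leaves the terminal alkene untouched.

Step 2
Reactants: 2 dec-9-enal
Product: 3 (1E)-1-iodoundeca-1,10-diene
Conditions: CrCl2 (6 equiv), CHI3 (2 equiv), THF/1,4-dioxane, 0 °C → rt
Reagents that add atoms: iodoform, IC(I)I
Why: Takai olefination, in which the geminal dichromium species formed from iodoform adds to the aldehyde and eliminates to the E-vinyl iodide, fixes the geometry of the future C12=C13 double bond.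

Step 3
Reactants: 3 (1E)-1-iodoundeca-1,10-diene; 4 5-chloropent-1-yne
Product: 5 (10E)-16-chlorohexadeca-1,10-dien-12-yne
Conditions: PdCl2(PPh3)2 (3 mol %), CuI (6 mol %), Et3N, THF, rt
Reagents that add atoms: none
Why: Sonogashira coupling of a vinyl iodide with a terminal alkyne proceeds at room temperature with retention of the E geometry, and the primary chloride and terminal alkene are inert to the palladium/copper system.

Step 4
Reactants: 5 (10E)-16-chlorohexadeca-1,10-dien-12-yne
Product: 6 (10E)-16-iodohexadeca-1,10-dien-12-yne
Conditions: NaI (3 equiv), acetone, reflux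
Reagents that add atoms: sodium iodide, [Na+].[I-]
Why: Finkelstein halide exchange, driven by precipitation of NaCl, gives the primary iodide needed for zinc insertion without touching the enyne.

Step 5
Reactants: 7 pent-4-enoic acid; 8 methyl acrylate (3 equiv)
Product: 9 (4E)-6-methoxy-6-oxohex-4-enoic acid
Conditions: second-generation Grubbs catalyst RuCl2(=CHPh)(H2IMes)(PCy3) (2 mol %), CH2Cl2, 40 °C
Reagents that add atoms: none
Why: Olefin cross-metathesis of an unhindered terminal alkene with an acrylate gives the E-enoate under thermodynamic control, and the free carboxylic acid is tolerated by the ruthenium carbene.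

Step 6
Reactants: 9 (4E)-6-methoxy-6-oxohex-4-enoic acid
Product: 10 methyl (2E)-6-chloro-6-oxohex-2-enoate
Conditions: (COCl)2 (1.2 equiv), DMF (cat.), CH2Cl2, 0 °C → rt; volatiles removed, used crude
Reagents that add atoms: oxalyl chloride, O=C(Cl)C(=O)Cl
Why: Acid chloride formation through the Vilsmeier-type chloroiminium species is neutral and leaves the conjugated methyl ester intact.

Step 7
Reactants: 6 (10E)-16-iodohexadeca-1,10-dien-12-yne; 10 methyl (2E)-6-chloro-6-oxohex-2-enoate
Product: 12 methyl (2E,12E)-6-oxodocosa-2,12,21-trien-10-ynoate, via alkylzinc iodide 11 (not isolated)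
Conditions: Zn dust (activated with BrCH2CH2Br, TMSCl), LiCl, THF, 40 °C; then 10, Pd(PPh3)4 (3 mol %), THF, 0 °C → rt
Reagents that add atoms: none
Why: LiCl-assisted direct zinc insertion gives an ester-tolerant alkylzinc iodide, and its palladium-catalysed Negishi acylation with the acid chloride should stop at the ketone without over-addition or conjugate addition to the enoate.

Step 8
Reactants: 12 methyl (2E,12E)-6-oxodocosa-2,12,21-trien-10-ynoate
Product: 13 methyl (2E,12E)-6-hydroperoxy-6-methoxydocosa-2,12,21-trien-10-ynoate (racemic at C6)
Conditions: urea–H2O2 (3 equiv), Sc(OTf)3 (10 mol %), MeOH, rt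
Reagents that add atoms: urea–hydrogen peroxide, NC(N)=O.OO; methanol, CO
Why: Lewis-acid-catalysed perketalization: the ketone condenses with methanol to a methoxy oxocarbenium ion that is captured by H2O2, while the enoate, enyne and alkenes are inert to H2O2 without base; C6 forms racemic and is corrected in step 9.

Step 9
Reactants: 13 methyl (2E,12E)-6-hydroperoxy-6-methoxydocosa-2,12,21-trien-10-ynoate
Product: 15 methyl 2-[(3S,6R)-6-[(6E)-hexadeca-6,15-dien-4-yn-1-yl]-6-methoxy-1,2-dioxan-3-yl]acetate, via C6-epimeric 3S dioxane mixture 14 (not isolated)
Conditions: BIMP urea catalyst (10 mol %), toluene, −20 °C; then MeOH (10 equiv), camphorsulfonic acid (30 mol %), CH2Cl2, 0 °C → rt; NaHCO3 quench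
Reagents that add atoms: methanol, CO (degenerate exchange of the C6 methoxy group during the equilibration)
Why: Proposed new method: the iminophosphorane deprotonates the hydroperoxy ketal O–H (much more acidic than an alcohol) while the urea N–H groups bind the ester carbonyl, the ion-paired peroxy anion adds to C3 and the protonated iminophosphorane protonates the ester enolate, closing the 1,2-dioxane by a 6-exo-trig conjugate addition (O2–C3 bond). The closest known reactions are the amine-mediated, non-enantioselective intramolecular conjugate addition of hydroperoxy ketals to enoates that gives 3-methoxy-1,2-dioxanes, and the iminophosphorane-catalysed enantioselective intramolecular oxa-Michael addition of alcohols to α,β-unsaturated esters; only the pairing of a hydroperoxide nucleophile with this chiral catalyst class is new. C3 (S) is set by the catalyst, which differentiates the enoate faces; the racemic C6 centre is remote from the forming bond and should not override it, so both enantiomers of 13 should enter the 3S series (14). C6 (R) is then set under thermodynamic control: camphorsulfonic acid/MeOH reversibly ionises the ketal (ring opening to the methoxy oxocarbenium ion or loss of methanol) and should funnel both epimers to the cis isomer with axial OMe (anomeric effect) and both carbon substituents equatorial, while the C3–O2 bond is never broken. The step needs conjugate addition and enolate protonation to outrun attack of the enolate on the O–O bond (epoxide formation) and retro-addition, which the adjacent proton donor, the non-polar solvent and the low temperature should secure; the isolated alkenes and the enyne are not electrophilic, and the sulfur-free catalyst should not be oxidised by the hydroperoxide.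

**Compound list**

1 | dec-9-en-1-ol | C=CCCCCCCCCO | starting material
2 | dec-9-enal | C=CCCCCCCCC=O | intermediate
3 | (1E)-1-iodoundeca-1,10-diene | C=CCCCCCCC/C=C/I | intermediate
4 | 5-chloropent-1-yne | C#CCCCCl | starting material
5 | (10E)-16-chlorohexadeca-1,10-dien-12-yne | C=CCCCCCCC/C=C/C#CCCCCl | intermediate
6 | (10E)-16-iodohexadeca-1,10-dien-12-yne | C=CCCCCCCC/C=C/C#CCCCI | intermediate
7 | pent-4-enoic acid | C=CCCC(=O)O | starting material
8 | methyl acrylate | C=CC(=O)OC | starting material
9 | (4E)-6-methoxy-6-oxohex-4-enoic acid | COC(=O)/C=C/CCC(=O)O | intermediate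
10 | methyl (2E)-6-chloro-6-oxohex-2-enoate | COC(=O)/C=C/CCC(Cl)=O | intermediate
11 | [(6E)-hexadeca-6,15-dien-4-yn-1-yl]zinc iodide (formed in the flask, not isolated) | C=CCCCCCCC/C=C/C#CCCC[Zn]I | intermediate
12 | methyl (2E,12E)-6-oxodocosa-2,12,21-trien-10-ynoate | C=CCCCCCCC/C=C/C#CCCCC(=O)CC/C=C/C(=O)OC | intermediate
13 | methyl (2E,12E)-6-hydroperoxy-6-methoxydocosa-2,12,21-trien-10-ynoate, racemic at C6 | C=CCCCCCCC/C=C/C#CCCCC(OC)(OO)CC/C=C/C(=O)OC | intermediate
14 | methyl 2-[(3S)-6-[(6E)-hexadeca-6,15-dien-4-yn-1-yl]-6-methoxy-1,2-dioxan-3-yl]acetate, mixture of C6 epimers (formed in the flask, not isolated) | C=CCCCCCCC/C=C/C#CCCCC1(OC)CC[C@@H](CC(=O)OC)OO1 | intermediate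
15 | methyl 2-[(3S,6R)-6-[(6E)-hexadeca-6,15-dien-4-yn-1-yl]-6-methoxy-1,2-dioxan-3-yl]acetate | C=CCCCCCCC/C=C/C#CCCC[C@]1(OC)CC[C@@H](CC(=O)OC)OO1 | target

**Step count and risks**

Total step count: 9. Longest linear sequence: 7 (steps 1, 2, 3, 4, 7, 8, 9).

Steps most likely to fail:

Step 9. The catalyst may discriminate the enoate faces insufficiently, in particular for the mismatched enantiomer of the racemic hydroperoxy ketal. Enantiomeric purity may also erode through reversible retro-addition, the ester enolate may be diverted into O–O cleavage and epoxide formation, or the hydroperoxide may deactivate the catalyst. The fallback uses known chemistry, sets out from 13 and comes back at 15. Cyclisation of 13 with Et2NH (cat.) in CF3CH2OH at rt, the established non-enantioselective amine-mediated conjugate addition, should give the dioxane stereoisomer mixture F1. Equilibration of C6 with camphorsulfonic acid/MeOH as in step 9 should then give the racemic cis-dioxane F2. The enantiomers of F2 would be separated by preparative HPLC on a chiral stationary phase (amylose tris(3,5-dimethylphenylcarbamate)); the (3S,6R)-enantiomer is 15.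

Step 8. The ketone/ketal/hydroperoxy ketal equilibrium in methanol may stop short or run on to the geminal bis-hydroperoxide, and the acidic peroxide medium may degrade the product. The fallback sets out from 12 and comes back at 13; it replaces the three-component equilibrium by kinetic Markovnikov addition of H2O2 to an enol ether in an aprotic solvent. Ketalization of 12 (HC(OMe)3, MeOH, pyridinium p-toluenesulfonate) should give the dimethyl ketal F3. Gassman-type elimination (TMSOTf, iPr2NEt, CH2Cl2, −20 °C) should give the methyl enol ether F4, formed together with its 5-ene regioisomer, which converges on the same product. Addition of anhydrous H2O2 in Et2O with catalytic pyridinium p-toluenesulfonate at 0 °C, the known route to α-alkoxy hydroperoxides, should give 13.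

Step 7. Zinc insertion may be sluggish or incomplete, the alkylzinc may homocouple, and the acylpalladium intermediate may decarbonylate or the enoate may suffer conjugate addition. The fallback sets out from 5 and comes back at 12; it builds the ketone from a nitrile and installs the enoate last by olefination, so steps 4 to 6 are not needed. Chloride 5 with Mg (THF, reflux, I2 initiation) should give the Grignard reagent F5. Its addition to commercial 4,4-dimethoxybutanenitrile (CuBr·SMe2 cat., THF) should give the N-magnesio ketimine F6. Work-up with aqueous HCl/THF hydrolyses the imine and the acetal to the keto aldehyde F7. Wittig olefination of F7 with Ph3P=CHCO2Me (CH2Cl2, rt), selective for the aldehyde and for the E-enoate, should give 12.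

**Further compounds**

F1 | step 9 | methyl 2-[6-[(6E)-hexadeca-6,15-dien-4-yn-1-yl]-6-methoxy-1,2-dioxan-3-yl]acetate, mixture of all ring stereoisomers | C=CCCCCCCC/C=C/C#CCCCC1(OC)CCC(CC(=O)OC)OO1
F2 | step 9 | racemic cis-dioxane, (3S,6R)- and (3R,6S)-enantiomers in equal amounts | C=CCCCCCCC/C=C/C#CCCC[C@]1(OC)CC[C@@H](CC(=O)OC)OO1.C=CCCCCCCC/C=C/C#CCCC[C@@]1(OC)CC[C@H](CC(=O)OC)OO1
F3 | step 8 | methyl (2E,12E)-6,6-dimethoxydocosa-2,12,21-trien-10-ynoate | C=CCCCCCCC/C=C/C#CCCCC(OC)(OC)CC/C=C/C(=O)OC
F4 | step 8 | methyl (2E,12E)-6-methoxydocosa-2,6,12,21-tetraen-10-ynoate (6-ene shown, formed with its 5-ene regioisomer) | C=CCCCCCCC/C=C/C#CCCC=C(OC)CC/C=C/C(=O)OC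
F5 | step 7 | [(6E)-hexadeca-6,15-dien-4-yn-1-yl]magnesium chloride | C=CCCCCCCC/C=C/C#CCCC[Mg]Cl
F6 | step 7 | N-chloromagnesio ketimine of (13E)-1,1-dimethoxyicosa-13,19-dien-11-yn-4-one | C=CCCCCCCC/C=C/C#CCCCC(=N[Mg]Cl)CCC(OC)OC
F7 | step 7 | (10E)-4-oxoicosa-10,19-dien-8-ynal | C=CCCCCCCC/C=C/C#CCCCC(=O)CCC=O
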